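**Remark on the chemistry:** the target has no stereocentre, so amino alcohol 1 is used as the racemate; its benzylic centre becomes C3 and is flattened in step 6, and compounds 1, 2, 6 and 8 are taken to be catalogue compounds.

## Analysis of the target

Lukianol B (17) is a flat, achiral 1H-pyrrolo[2,1-c][1,4]oxazin-1-one: a pyrrole (N5, C6, C7, C8, C8a) fused through the N5–C8a bond to an unsaturated six-membered lactone (C1, O2, C3, C4, N5, C8a). It carries a 4-hydroxyphenyl group on C3, a 3-iodo-4-hydroxyphenyl group on C7 and a 4-hydroxyphenyl group on C8, while C4 and C6 carry hydrogen. With no stereocentre, the problem is one of regiochemistry: three nearly identical phenol rings must sit on three defined carbons, and only the ring on C7 may carry iodine. The sensitive groups are the aryl iodide (lost under palladium or nickel catalysis, strong reductants and halogen–metal exchange), the enol lactone (opened by base and nucleophiles), and the phenols and pyrrole (easily oxidised once the phenols are free). A late iodination would have to choose among three phenol rings and between mono- and di-substitution, so the iodine is best carried from the start on its own building block, which in turn rules out cross-coupling for the aryl–pyrrole bonds. The route rests on one observation: the lactone ring, read two hydrogens richer at C3–C4, is a 6-aryl-morpholin-2-one whose nitrogen (N5) and acidic α-carbon (C8a) are the two ends of an azomethine ylide. The remaining pyrrole carbons C6, C7 and C8 with their two aryl groups are then a 2,3-diarylacrolein.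

## Retrosynthetic reasoning

**17 to 16.** The last bonds touched are the three O–methyl bonds, which leads back to tri-O-methyl ether 16. Methyl ethers make all building blocks simple anisole derivatives that survive every earlier condition, whereas free phenols would not survive the quinone oxidations. The forward step must cleave three aryl methyl ethers with a boron trihalide without opening the enol lactone or removing iodine. It is placed after the C3=C4 double bond is in, because the benzylic C3–O bond of 15 would ionise under a strong Lewis acid.

**16 to 15.** Adding two hydrogens across C3=C4 gives dihydro lactone 15. No bond is cut, but this change of oxidation level opens the main disconnection: with C3 and C4 saturated the lactone ring can come from a stable amino lactone, whereas the unsaturated version would be a free enamine. The forward step is a dehydrogenation of a CH–CH2 unit flanked by an anisyl ring, the lactone oxygen and the pyrrole nitrogen. It is driven by conjugation and removes the only stereocentre of 15.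

**15 to 5 and 11.** The pyrrole is cut at N5–C6 and C8–C8a. These are the two bonds that a condensation followed by a 1,5-electrocyclization makes, through iminium ion 12, azomethine ylide 13 and pyrroline 14. The cut divides the skeleton into two halves of similar size: morpholinone salt 5 brings C1, O2, C3, C4, N5, C8a and the C3 aryl group, and enal 11 brings C6, C7, C8 and both pyrrole aryl groups. Regiochemistry is fixed by connectivity, since the formyl carbon can only become C6 and the β-carbon can only bond to C8a. No metal is involved, so the iodide is safe. Cutting the aryl–C7 or aryl–C8 bonds instead would need cross-coupling in the presence of the iodide.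

**11 to 9, and 9 to 7 and 8.** Enal 11 is traced to acrylic acid 9, one oxidation level higher, because 9 comes from a Perkin condensation of arylacetic acid 7 with aldehyde 8. That condensation forms the C7=C8 bond and gives the E isomer, which is the geometry the electrocyclization wants. A direct crossed aldol of the corresponding enolisable aldehyde with the electron-rich, poorly electrophilic 8 would compete with self-condensation. The forward reduction from acid to aldehyde goes through acid chloride 10.

**7 to 6.** The C–I bond is cut to give acid 6. The methoxy group directs iodination to its ortho position and the para position is blocked, so a single regioisomer is expected. The iodine is therefore on the correct ring from the second step on.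

**5 to 1 and 2.** Morpholinone salt 5 is cut at the N–CH2 bond and at the lactone acyl–oxygen bond, giving amino alcohol 1 and bromoacetate 2. An aryl ester is chosen so that, after N-alkylation to 3, the secondary benzylic hydroxyl closes the lactone under neutral conditions to give free base 4. An ordinary alkyl ester would need hot acid, which the 4-methoxybenzylic alcohol would not tolerate. Free base 4 is trapped at once as hydrochloride 5, because a free amino lactone acylates itself; the salt is the form that is stored and carried into the key step.

## Alternatives that were turned down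

**Alternative 1:** The pyrrole is cut at the C7–aryl bond and at C8–C8a. The precursor is methyl 2-{[3-(4-methoxyphenyl)prop-2-yn-1-yl](4-methylphenylsulfonyl)amino}-2-oxoacetate A1, which would react with (4-isopropoxyphenyl)boronic acid A2 under Ni(OAc)2 catalysis. The aryl group of A2 adds to the alkyne carbon of A1 that becomes C7, and the alkenylnickel at C8 isomerises until it can reach the amide carbonyl of the oxamate. Addition there forms C8–C8a, and loss of water gives methyl 4-(4-isopropoxyphenyl)-3-(4-methoxyphenyl)-1-(4-methylphenylsulfonyl)pyrrole-2-carboxylate A3.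
- For it: the assembly is modular and catalytic, and regiochemistry is set by the insertion. The pyrrole A3 arrives aromatic without an oxidant. The lactone can later be closed as an enol lactone from an N-phenacyl acid, so no C3–C4 dehydrogenation is needed. On these last two points it is stronger than the chosen route, which uses a quinone twice.
- Against it: nickel inserts into aryl–iodine bonds, so the ring that A2 delivers to C7 must enter without iodine and under a different ether (isopropyl against methyl). It must then be unmasked selectively and iodinated once, ortho to the free phenol, where mono- against di-iodination is controlled by stoichiometry alone. After A3 there remain detosylation, N-alkylation, saponification, lactonisation, selective dealkylation, iodination and demethylation, on top of the preparation of A1.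
- Comparison: the chosen strategy carries iodine from its second step, uses no transition metal and needs seven steps in all.

**Alternative 2:** The pyrrole is cut at N5–C6, C7–C8 and N5–C8a into three components: 2,2-dimethoxy-2-(4-methoxyphenyl)ethanamine A4, (3-iodo-4-methoxyphenyl)acetaldehyde A5 and methyl 3-(4-methoxyphenyl)-2-nitroprop-2-enoate A6. A4 and A5 form an imine, whose enamine tautomer adds to A6, and nitrogen then closes onto the nitro-bearing carbon with loss of the nitro group. The product is methyl 1-[2,2-dimethoxy-2-(4-methoxyphenyl)ethyl]-4-(3-iodo-4-methoxyphenyl)-3-(4-methoxyphenyl)pyrrole-2-carboxylate A7.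
- For it: one pot sets all three aryl groups and the iodine. The ring is aromatic through loss of nitrous acid, without an oxidant. The masked ketone in the side chain of A7 gives the enol lactone at the correct oxidation level. In these respects it matches or beats the chosen route.
- Against it: all three components have to be made, and two are delicate (A5 self-condenses, A6 polymerises and adds nucleophiles at will). A4 may add directly to A6 before the imine forms. The ring-closing step asks nitrogen to displace nitrite from a carbon that is a nucleophilic nitronate after the conjugate addition, so reprotonation and elimination must win over retro-Michael and Nef-type paths. After A7 there are still ketal hydrolysis, saponification, lactonisation and demethylation.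
- Comparison: the chosen strategy uses two stable partners instead of three reactive ones, and its bond-forming events are intramolecular once the iminium has formed.

**Alternative 3:** The pyrrole is cut at the C8=C8a bond. The precursor is the N-oxalyl enaminone methyl 2-{[(1Z)-2-(4-isopropoxyphenyl)-3-(4-methoxyphenyl)-3-oxoprop-1-en-1-yl]amino}-2-oxoacetate A8. Low-valent titanium, made from TiCl3 and potassium graphite (C8K), would couple the aryl ketone of A8 with its oxalyl amide carbonyl reductively to give methyl 4-(4-isopropoxyphenyl)-3-(4-methoxyphenyl)-1H-pyrrole-2-carboxylate A9.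
- For it: reductive oxo–amide coupling is a direct way to a 3,4-diarylpyrrole-2-carboxylate, and A8 comes from a simple deoxybenzoin by formylation and acylation. The NH pyrrole A9 is well set for N-phenacylation and enol lactonisation, again without dehydrogenating C3–C4. On that point it is stronger than the chosen route.
- Against it: the titanium reagent is a strong, stoichiometric, air-sensitive reductant that would cleave an aryl iodide, so A8 cannot carry iodine. Iodine must therefore be introduced after A9, by the same selective unmasking and mono-iodination as in Alternative 1. The step count from the deoxybenzoin to the target is roughly twice that of the chosen route.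
- Comparison: the chosen strategy offers early, unambiguous placement of iodine, metal-free conditions and a shorter sequence, at the price of two oxidation-level adjustments.

Key step: step 5

## Route

Step 1
Reactants: 1 racemic 2-amino-1-(4-methoxyphenyl)ethanol; 2 phenyl bromoacetate
Product: 5 racemic 6-(4-methoxyphenyl)morpholin-2-one hydrochloride, via phenyl glycinate 3 (not isolated), via free-base morpholinone 4 (not isolated)
Conditions: i-Pr2NEt, MeCN, 0 °C → 40 °C; then aq NaHCO3 wash, HCl (2 M in Et2O), EtOAc, 0 °C
Reagents that add atoms: hydrogen chloride, SMILES Cl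
Why: SN2 N-alkylation of the primary amine by the α-bromo ester gives 3, whose activated aryl ester is attacked by the benzylic hydroxyl (6-exo-trig lactonisation) under neutral conditions to give 4. Immediate protonation precipitates 5 away from the phenol, stops self-aminolysis of the amino lactone, and the β-ammonium group protects the 4-methoxybenzylic C–O bond against ionisation; no stereocentre is set.

Step 2
Reactants: 6 (4-methoxyphenyl)acetic acid
Product: 7 (3-iodo-4-methoxyphenyl)acetic acid
Conditions: N-iodosuccinimide, CF3CO2H (cat.), MeCN, rt
Reagents that add atoms: N-iodosuccinimide, SMILES O=C1CCC(=O)N1I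
Why: Electrophilic aromatic iodination of an anisole; the methoxy group directs ortho because para is blocked, and the two ortho positions are equivalent, so one mono-iodide is expected.

Step 3
Reactants: 7 (3-iodo-4-methoxyphenyl)acetic acid; 8 4-methoxybenzaldehyde
Product: 9 (E)-2-(3-iodo-4-methoxyphenyl)-3-(4-methoxyphenyl)prop-2-enoic acid
Conditions: Ac2O, Et3N, 120 °C; then H2O, aq HCl
Reagents that add atoms: none
Why: Perkin condensation (Oglialoro variant): the arylacetic acid, activated in the flask by the anhydride and enolised by Et3N, adds to the aldehyde and eliminates to form the C7=C8 bond. This reaction type gives the E acid with the two aryl groups cis, and the aryl iodide is inert.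

Step 4
Reactants: 9 (E)-2-(3-iodo-4-methoxyphenyl)-3-(4-methoxyphenyl)prop-2-enoic acid
Product: 11 (E)-2-(3-iodo-4-methoxyphenyl)-3-(4-methoxyphenyl)prop-2-enal, via acid chloride 10 (not isolated)
Conditions: (COCl)2, DMF (cat.), CH2Cl2, 0 °C → rt; then LiAlH(OtBu)3, THF, −78 °C
Reagents that add atoms: none
Why: Acid chloride formation followed by partial reduction with a hindered alkoxyaluminium hydride, which stops at the aldehyde at low temperature. The hindered conjugated enal is slow to reduce further, and the aryl iodide and alkene geometry are not affected.

Step 5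
Reactants: 5 racemic 6-(4-methoxyphenyl)morpholin-2-one hydrochloride; 11 (E)-2-(3-iodo-4-methoxyphenyl)-3-(4-methoxyphenyl)prop-2-enal
Product: 15 7-(3-iodo-4-methoxyphenyl)-3,8-bis(4-methoxyphenyl)-3,4-dihydro-1H-pyrrolo[2,1-c][1,4]oxazin-1-one (racemic), via iminium ion 12 (not isolated), via azomethine ylide 13 (not isolated), via pyrroline 14 (not isolated)
Conditions: 4 Å MS, MeCN–ClCH2CH2Cl, 70 °C; then NaOAc, 70 °C; then DDQ, 0 °C → rt
Reagents that add atoms: none
Why: The secondary ammonium chloride 5 condenses with enal 11 by addition and loss of water, as amine salts do with enals in iminium catalysis, and the sieves draw the equilibrium to iminium chloride 12, which makes N5–C6 without leaving a stock of neutral amino lactone to acylate itself. The C8a–H of 12 lies between the iminium nitrogen and the lactone carbonyl, so acetate, added only when 11 is consumed, removes it to give the lactone-stabilised vinyl azomethine ylide 13; the C4–H has no carbonyl next to it and is left alone, which fixes the end of the dipole. Ylide 13 is a five-atom, six-electron system (C8a, N5, C6, C7, C8) that closes thermally by disrotatory 1,5-electrocyclization to 2-pyrroline 14, forming C8–C8a; in Baldwin's terms the closure is 5-endo-trig, permitted here because it is pericyclic. The closest known reaction type is the annulation of cyclic secondary amines and α-amino esters with enals through conjugated azomethine ylides, together with the aldehyde-derived ylides of morpholin-2-ones. The E geometry of 11 puts hydrogen on the inside of the C8 terminus and the lactone ring holds C1 on the outside at C8a, and since no free aldehyde is left when the ylide forms, ring closure should outrun intermolecular cycloaddition. The stereocentres formed at C8 and C8a are removed when DDQ, added cold to the same flask, dehydrogenates 14 to pyrrole 15; no stereocentre is set and C3 stays racemic. At that temperature DDQ should leave the C3–C4 bond and the aryl iodide alone, and regiochemistry is fixed by connectivity: the formyl carbon becomes C6 and the anisyl-bearing carbon bonds to C8a.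

Step 6
Reactants: 15 7-(3-iodo-4-methoxyphenyl)-3,8-bis(4-methoxyphenyl)-3,4-dihydro-1H-pyrrolo[2,1-c][1,4]oxazin-1-one (racemic)
Product: 16 7-(3-iodo-4-methoxyphenyl)-3,8-bis(4-methoxyphenyl)-1H-pyrrolo[2,1-c][1,4]oxazin-1-one
Conditions: DDQ, PhMe, 100 °C
Reagents that add atoms: none
Why: Quinone dehydrogenation: DDQ abstracts hydride from the 4-methoxybenzylic C3–H (or oxidises the arylpyrrole by electron transfer, after which C4–H is lost), and loss of the neighbouring proton gives the conjugated enol lactone. This is the reaction type used to dehydrogenate 5,6-dihydropyrrolo[2,1-a]isoquinolines and flavanones; it removes the C3 stereocentre and leaves the iodide alone.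

Step 7
Reactants: 16 7-(3-iodo-4-methoxyphenyl)-3,8-bis(4-methoxyphenyl)-1H-pyrrolo[2,1-c][1,4]oxazin-1-one
Product: 17 lukianol B, 3,8-bis(4-hydroxyphenyl)-7-(4-hydroxy-3-iodophenyl)-1H-pyrrolo[2,1-c][1,4]oxazin-1-one
Conditions: BBr3, CH2Cl2, −78 °C → rt; then MeOH, H2O
Reagents that add atoms: none
Why: Lewis acid cleavage of aryl methyl ethers (boron coordinates the ether oxygen, bromide attacks the methyl group). The vinylogous, pyranone-like lactone and the aryl iodide are expected to tolerate BBr3 at or below room temperature, and the benzylic C3 is now sp2, so it cannot ionise.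

## Compound list

1 | 2-amino-1-(4-methoxyphenyl)ethanol (racemic) | NCC(O)c1ccc(OC)cc1 | starting material
2 | phenyl bromoacetate | O=C(CBr)Oc1ccccc1 | starting material
3 | phenyl N-[2-hydroxy-2-(4-methoxyphenyl)ethyl]glycinate (racemic, not isolated) | O=C(CNCC(O)c1ccc(OC)cc1)Oc1ccccc1 | intermediate
4 | 6-(4-methoxyphenyl)morpholin-2-one (racemic free base, not isolated) | O=C1CNCC(c2ccc(OC)cc2)O1 | intermediate
5 | 6-(4-methoxyphenyl)morpholin-2-one hydrochloride (racemic) | O=C1CNCC(c2ccc(OC)cc2)O1.Cl | intermediate
6 | (4-methoxyphenyl)acetic acid | COc1ccc(CC(=O)O)cc1 | starting material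
7 | (3-iodo-4-methoxyphenyl)acetic acid | COc1ccc(CC(=O)O)cc1I | intermediate
8 | 4-methoxybenzaldehyde | COc1ccc(C=O)cc1 | starting material
9 | (E)-2-(3-iodo-4-methoxyphenyl)-3-(4-methoxyphenyl)prop-2-enoic acid | OC(=O)/C(c1ccc(OC)c(I)c1)=C/c1ccc(OC)cc1 | intermediate
10 | (E)-2-(3-iodo-4-methoxyphenyl)-3-(4-methoxyphenyl)prop-2-enoyl chloride (not isolated) | ClC(=O)/C(c1ccc(OC)c(I)c1)=C/c1ccc(OC)cc1 | intermediate
11 | (E)-2-(3-iodo-4-methoxyphenyl)-3-(4-methoxyphenyl)prop-2-enal | O=C/C(c1ccc(OC)c(I)c1)=C/c1ccc(OC)cc1 | intermediate
12 | 4-[(2E)-2-(3-iodo-4-methoxyphenyl)-3-(4-methoxyphenyl)prop-2-en-1-ylidene]-6-(4-methoxyphenyl)-2-oxomorpholin-4-ium chloride (racemic, not isolated) | O=C1C[N+](=C/C(c2ccc(OC)c(I)c2)=C/c2ccc(OC)cc2)CC(c2ccc(OC)cc2)O1.[Cl-] | intermediate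
13 | 4-[(2E)-2-(3-iodo-4-methoxyphenyl)-3-(4-methoxyphenyl)prop-2-en-1-ylidene]-6-(4-methoxyphenyl)-2-oxomorpholin-4-ium-3-ide, the azomethine ylide (racemic, not isolated) | O=C1[CH-][N+](=C/C(c2ccc(OC)c(I)c2)=C/c2ccc(OC)cc2)CC(c2ccc(OC)cc2)O1 | intermediate
14 | 7-(3-iodo-4-methoxyphenyl)-3,8-bis(4-methoxyphenyl)-3,4,8,8a-tetrahydro-1H-pyrrolo[2,1-c][1,4]oxazin-1-one (mixture of racemic diastereomers, not isolated) | O=C1OC(c2ccc(OC)cc2)CN2C=C(c3ccc(OC)c(I)c3)C(c3ccc(OC)cc3)C12 | intermediate
15 | 7-(3-iodo-4-methoxyphenyl)-3,8-bis(4-methoxyphenyl)-3,4-dihydro-1H-pyrrolo[2,1-c][1,4]oxazin-1-one (racemic) | O=C1OC(c2ccc(OC)cc2)Cn2cc(-c3ccc(OC)c(I)c3)c(-c3ccc(OC)cc3)c12 | intermediate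
16 | 7-(3-iodo-4-methoxyphenyl)-3,8-bis(4-methoxyphenyl)-1H-pyrrolo[2,1-c][1,4]oxazin-1-one | O=c1oc(-c2ccc(OC)cc2)cn2cc(-c3ccc(OC)c(I)c3)c(-c3ccc(OC)cc3)c12 | intermediate
17 | lukianol B, 3,8-bis(4-hydroxyphenyl)-7-(4-hydroxy-3-iodophenyl)-1H-pyrrolo[2,1-c][1,4]oxazin-1-one | O=c1oc(-c2ccc(O)cc2)cn2cc(-c3ccc(O)c(I)c3)c(-c3ccc(O)cc3)c12 | target

## Step count and least certain steps

Total: 7 steps. Longest linear sequence: 6 steps (steps 2, 3, 4, 5, 6, 7 from acid 6); step 1 is a one-step branch.

**Step 5 (key step).** The most likely failures are incomplete condensation of the ammonium salt with the α,β-disubstituted enal, which is slow to form an iminium ion, and, as a consequence, capture of the ylide by the carbonyl group of enal still present (oxazolidine-type cycloaddition) in competition with ring closure. Opening of the lactone by the water of condensation before the sieves take it up is a further risk. The fallback sets out from 11 and returns at 16. Enal 11 is condensed with glycine methyl ester hydrochloride (Et3N, MgSO4, CH2Cl2) to the imine methyl N-[(2E)-2-(3-iodo-4-methoxyphenyl)-3-(4-methoxyphenyl)prop-2-en-1-ylidene]glycinate F1. DBU in hot toluene deprotonates the glycine carbon, and the 2-azapentadienyl system so formed electrocyclises to methyl 4-(3-iodo-4-methoxyphenyl)-3-(4-methoxyphenyl)-3,4-dihydro-2H-pyrrole-2-carboxylate F2. DDQ then gives methyl 4-(3-iodo-4-methoxyphenyl)-3-(4-methoxyphenyl)-1H-pyrrole-2-carboxylate F3. N-Alkylation with 2-bromo-1-(4-methoxyphenyl)ethanone (K2CO3, acetone) gives methyl 4-(3-iodo-4-methoxyphenyl)-3-(4-methoxyphenyl)-1-[2-(4-methoxyphenyl)-2-oxoethyl]-1H-pyrrole-2-carboxylate F4, and saponification (KOH, aqueous EtOH) gives 4-(3-iodo-4-methoxyphenyl)-3-(4-methoxyphenyl)-1-[2-(4-methoxyphenyl)-2-oxoethyl]-1H-pyrrole-2-carboxylic acid F5. Cyclodehydration (Ac2O, NaOAc, heat) closes enol lactone 16 at the final oxidation level, so step 6 is bypassed as well.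

**Step 6.** The most likely failure is sluggish hydride abstraction at C3, because the acyloxy group and the pyrrole ester both withdraw electrons, with oxidative degradation of the electron-rich arylpyrrole taking over at the temperature needed. Radical bromination and elimination is not a remedy, since an electrophilic bromine source would attack the free C6 position. The fallback sets out from 15 and returns at 16. LiOH in aqueous THF opens the lactone, and careful acidification gives 1-[2-hydroxy-2-(4-methoxyphenyl)ethyl]-4-(3-iodo-4-methoxyphenyl)-3-(4-methoxyphenyl)-1H-pyrrole-2-carboxylic acid F6. Dess–Martin periodinane (NaHCO3, CH2Cl2) oxidises the benzylic alcohol to the keto acid F5 already described under step 5, and Ac2O and NaOAc with heating close the enol lactone 16.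

**Step 1.** The most likely failures are double N-alkylation, N-acylation by the active ester, and oligomerisation of free base 4 by intermolecular aminolysis while the hindered secondary alcohol lactonises slowly. The fallback sets out from 1 and returns at 15. Amino alcohol 1, in excess, is alkylated with ethyl bromoacetate (Et3N, THF, 0 °C) to ethyl N-[2-hydroxy-2-(4-methoxyphenyl)ethyl]glycinate F7, a secondary amino ester that can be purified and stored. F7 and enal 11 are taken through the condensation, ylide formation, electrocyclization and DDQ oxidation of step 5 (PhCO2H cat., 4 Å MS, toluene, 80 °C; then DDQ), now on an acyclic N-alkyl glycinate, which should give ethyl 1-[2-hydroxy-2-(4-methoxyphenyl)ethyl]-4-(3-iodo-4-methoxyphenyl)-3-(4-methoxyphenyl)-1H-pyrrole-2-carboxylate F8. K2CO3 (cat.) in hot toluene, with removal of the alcohol formed, closes lactone 15; acid is avoided at this stage because the benzylic alcohol is no longer protected by an ammonium group.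

**Step 4.** The most likely failures are over-reduction of the aldehyde to the allylic alcohol, and some loss of alkene geometry at the acid chloride stage through reversible addition of chloride. The fallback sets out from 9 and returns at 11. Acid 9 is methylated (MeI, K2CO3, DMF) to methyl (E)-2-(3-iodo-4-methoxyphenyl)-3-(4-methoxyphenyl)prop-2-enoate F9. The ester is reduced fully on purpose (i-Bu2AlH, CH2Cl2, −78 °C) to (E)-2-(3-iodo-4-methoxyphenyl)-3-(4-methoxyphenyl)prop-2-en-1-ol F10, and MnO2 in CH2Cl2 oxidises the allylic alcohol selectively to enal 11.

## Further compounds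

F1 | step 5 | methyl N-[(2E)-2-(3-iodo-4-methoxyphenyl)-3-(4-methoxyphenyl)prop-2-en-1-ylidene]glycinate | COC(=O)CN=C/C(c1ccc(OC)c(I)c1)=C/c1ccc(OC)cc1
F2 | step 5 | methyl 4-(3-iodo-4-methoxyphenyl)-3-(4-methoxyphenyl)-3,4-dihydro-2H-pyrrole-2-carboxylate (mixture of racemic diastereomers) | COC(=O)C1N=CC(c2ccc(OC)c(I)c2)C1c1ccc(OC)cc1
F3 | step 5 | methyl 4-(3-iodo-4-methoxyphenyl)-3-(4-methoxyphenyl)-1H-pyrrole-2-carboxylate | COC(=O)c1[nH]cc(-c2ccc(OC)c(I)c2)c1-c1ccc(OC)cc1
F4 | step 5 | methyl 4-(3-iodo-4-methoxyphenyl)-3-(4-methoxyphenyl)-1-[2-(4-methoxyphenyl)-2-oxoethyl]-1H-pyrrole-2-carboxylate | COC(=O)c1c(-c2ccc(OC)cc2)c(-c2ccc(OC)c(I)c2)cn1CC(=O)c1ccc(OC)cc1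
F5 | step 5 | 4-(3-iodo-4-methoxyphenyl)-3-(4-methoxyphenyl)-1-[2-(4-methoxyphenyl)-2-oxoethyl]-1H-pyrrole-2-carboxylic acid | OC(=O)c1c(-c2ccc(OC)cc2)c(-c2ccc(OC)c(I)c2)cn1CC(=O)c1ccc(OC)cc1
F6 | step 6 | 1-[2-hydroxy-2-(4-methoxyphenyl)ethyl]-4-(3-iodo-4-methoxyphenyl)-3-(4-methoxyphenyl)-1H-pyrrole-2-carboxylic acid (racemic) | OC(=O)c1c(-c2ccc(OC)cc2)c(-c2ccc(OC)c(I)c2)cn1CC(O)c1ccc(OC)cc1
F7 | step 1 | ethyl N-[2-hydroxy-2-(4-methoxyphenyl)ethyl]glycinate (racemic) | CCOC(=O)CNCC(O)c1ccc(OC)cc1
F8 | step 1 | ethyl 1-[2-hydroxy-2-(4-methoxyphenyl)ethyl]-4-(3-iodo-4-methoxyphenyl)-3-(4-methoxyphenyl)-1H-pyrrole-2-carboxylate (racemic) | CCOC(=O)c1c(-c2ccc(OC)cc2)c(-c2ccc(OC)c(I)c2)cn1CC(O)c1ccc(OC)cc1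
F9 | step 4 | methyl (E)-2-(3-iodo-4-methoxyphenyl)-3-(4-methoxyphenyl)prop-2-enoate | COC(=O)/C(c1ccc(OC)c(I)c1)=C/c1ccc(OC)cc1
F10 | step 4 | (E)-2-(3-iodo-4-methoxyphenyl)-3-(4-methoxyphenyl)prop-2-en-1-ol | OC/C(c1ccc(OC)c(I)c1)=C/c1ccc(OC)cc1
A1 | alternative 1 | methyl 2-{[3-(4-methoxyphenyl)prop-2-yn-1-yl](4-methylphenylsulfonyl)amino}-2-oxoacetate | COC(=O)C(=O)N(CC#Cc1ccc(OC)cc1)S(=O)(=O)c1ccc(C)cc1
A2 | alternative 1 | (4-isopropoxyphenyl)boronic acid | CC(C)Oc1ccc(B(O)O)cc1
A3 | alternative 1 | methyl 4-(4-isopropoxyphenyl)-3-(4-methoxyphenyl)-1-(4-methylphenylsulfonyl)pyrrole-2-carboxylate | COC(=O)c1c(-c2ccc(OC)cc2)c(-c2ccc(OC(C)C)cc2)cn1S(=O)(=O)c1ccc(C)cc1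
A4 | alternative 2 | 2,2-dimethoxy-2-(4-methoxyphenyl)ethanamine | NCC(OC)(OC)c1ccc(OC)cc1
A5 | alternative 2 | (3-iodo-4-methoxyphenyl)acetaldehyde | O=CCc1ccc(OC)c(I)c1
A6 | alternative 2 | methyl 3-(4-methoxyphenyl)-2-nitroprop-2-enoate (alkene geometry not defined) | COC(=O)C(=Cc1ccc(OC)cc1)[N+](=O)[O-]
A7 | alternative 2 | methyl 1-[2,2-dimethoxy-2-(4-methoxyphenyl)ethyl]-4-(3-iodo-4-methoxyphenyl)-3-(4-methoxyphenyl)pyrrole-2-carboxylate | COC(=O)c1c(-c2ccc(OC)cc2)c(-c2ccc(OC)c(I)c2)cn1CC(OC)(OC)c1ccc(OC)cc1
A8 | alternative 3 | methyl 2-{[(1Z)-2-(4-isopropoxyphenyl)-3-(4-methoxyphenyl)-3-oxoprop-1-en-1-yl]amino}-2-oxoacetate | COC(=O)C(=O)N/C=C(/c1ccc(OC(C)C)cc1)C(=O)c1ccc(OC)cc1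
A9 | alternative 3 | methyl 4-(4-isopropoxyphenyl)-3-(4-methoxyphenyl)-1H-pyrrole-2-carboxylate | COC(=O)c1[nH]cc(-c2ccc(OC(C)C)cc2)c1-c1ccc(OC)cc1
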